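**Plan**

- Retrosynthetic cuts, in order: C3–C4 (ring closure by Ni/Cr alkenyl iodide–aldehyde addition); C4=C5 (Z-iodo-olefination of a C5 aldehyde); the epoxide oxygen and the C8 ester; the lactone bonds O–C6 and C11–C12 (CO2); C7–C8 (Evans aldol); C1–C2 and C10–CH3 (carboalumination/ethylene oxide).
- Forward order: a C8–C10/C1–C3 aldehyde and a malic-acid-derived C5–C7/C11 imide are joined by aldol; C11 becomes a 2-iodoalkene and C5/C6 an oxirane; CO2 then builds the butyrolactone; Z-vinyl iodide, furoate and epoxide follow; the ten-membered ring closes last and frees the C3 hydroxyl.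
- Feature used by the key event: the lactone carbon C6 sits 1,3 (through C7) to the sp2 carbon C11, and its other neighbour C5 is the later alkene CH. C6 can therefore be carried as the inner carbon of a terminal C5–C6 oxirane that is inert to organolithium, while C11 carries lithium; CO2 bridges vinyl C11 and oxirane C6 into the five-membered lactone ring and releases C5–OH as the handle for C4=C5.
- Stereochemistry: C6 from (S)-malic acid (dioxolane, then (S)-oxirane, inverted once by the carboxylate); C7 and C8 from the (S)-benzyloxazolidinone syn-aldol; C1/C10 from Shi epoxidation; E-C1=C10 from syn-carboalumination; Z-C4=C5 from the iodo-Wittig; C3 from the ring-closing addition (substrate control, correctable).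

Key step: step 15

Remark: locants C1–C15 are the germacrane-type positions of the target (C6 lactone CH–O, C7 ring-fusion CH, C8 ester carbinol, C9 CH2, C10/C1 oxirane carbons, C2 CH2, C3 carbinol, C4=C5 ring alkene, C11=C13 exocyclic methylene, C12 lactone C=O, C14/C15 methyls on C10/C4). The target is read as 1R,3S,4Z,6S,7R,8R,10R with a cis-fused lactone. Compounds 1, 7 and 9 and all named reagents are taken as commercial.

**Step 1**
Reactants: 1 tert-butyl(but-3-yn-1-yloxy)dimethylsilane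
Product: 3 (3E)-6-{[tert-butyl(dimethyl)silyl]oxy}-4-methylhex-3-en-1-ol, via alkenyldimethylalane 2 (not isolated)
Conditions: AlMe3, Cp2ZrCl2 (cat.), CH2Cl2, 0 °C to rt; n-BuLi, THF, −30 °C; ethylene oxide, −30 to 0 °C
Reagents that add atoms: trimethylaluminium C[Al](C)C; ethylene oxide C1CO1
Why: Negishi zirconium-catalysed carboalumination adds CH3 and Al syn across the terminal alkyne (Al at the terminus), fixing the E C1=C10 geometry, and the derived alanate opens ethylene oxide with retention to add C2–C3.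

**Step 2**
Reactants: 3 (3E)-6-{[tert-butyl(dimethyl)silyl]oxy}-4-methylhex-3-en-1-ol
Product: 4 tert-butyl({(3E)-6-[(4-methoxyphenyl)methoxy]-3-methylhex-3-en-1-yl}oxy)dimethylsilane
Conditions: NaH, PMBCl, Bu4NI (cat.), THF/DMF, 0 °C to rt
Reagents that add atoms: 4-methoxybenzyl chloride COc1ccc(CCl)cc1
Why: Williamson etherification masks the C3 oxygen with a group that should survive fluoride, organolithium and HF and leave under neutral DDQ conditions.

**Step 3**
Reactants: 4 tert-butyl({(3E)-6-[(4-methoxyphenyl)methoxy]-3-methylhex-3-en-1-yl}oxy)dimethylsilane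
Product: 5 (3E)-6-[(4-methoxyphenyl)methoxy]-3-methylhex-3-en-1-ol
Conditions: TBAF, THF, 0 °C to rt
Reagents that add atoms: none
Why: Fluoride desilylation frees the primary C8 alcohol and leaves the PMB ether and the alkene untouched.

**Step 4**
Reactants: 5 (3E)-6-[(4-methoxyphenyl)methoxy]-3-methylhex-3-en-1-ol
Product: 6 (3E)-6-[(4-methoxyphenyl)methoxy]-3-methylhex-3-enal
Conditions: Dess–Martin periodinane, CH2Cl2, 0 °C to rt; short silica pad, used at once
Reagents that add atoms: none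
Why: Dess–Martin oxidation is neutral and base-free, so the β,γ-unsaturated aldehyde should not slip into conjugation before it is used.

**Step 5**
Reactants: 7 methyl [(4S)-2,2-dimethyl-1,3-dioxolan-4-yl]acetate
Product: 8 [(4S)-2,2-dimethyl-1,3-dioxolan-4-yl]acetic acid
Conditions: LiOH, THF/H2O, 0 °C to rt; cold dilute HCl to pH 4
Reagents that add atoms: lithium hydroxide [Li+].[OH-]
Why: Ester saponification, with acidification held at pH 4 so that the acetonide carrying the (S)-malic-acid centre (future C6) survives.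

**Step 6**
Reactants: 8 [(4S)-2,2-dimethyl-1,3-dioxolan-4-yl]acetic acid; 9 (4S)-4-benzyl-1,3-oxazolidin-2-one
Product: 10 (4S)-4-benzyl-3-{[(4S)-2,2-dimethyl-1,3-dioxolan-4-yl]acetyl}-1,3-oxazolidin-2-one
Conditions: DCC, DMAP (cat.), CH2Cl2, 0 °C to rt
Reagents that add atoms: none
Why: Steglich-type carbodiimide/DMAP N-acylation attaches the Evans auxiliary under neutral conditions that spare the acetonide.

**Step 7**
Reactants: 10 (4S)-4-benzyl-3-{[(4S)-2,2-dimethyl-1,3-dioxolan-4-yl]acetyl}-1,3-oxazolidin-2-one; 6 (3E)-6-[(4-methoxyphenyl)methoxy]-3-methylhex-3-enal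
Product: 12 (4S)-4-benzyl-3-[(2R,3R,5E)-2-[(4S)-2,2-dimethyl-1,3-dioxolan-4-yl]-3-hydroxy-8-[(4-methoxyphenyl)methoxy]-5-methyloct-5-enoyl]-1,3-oxazolidin-2-one, via Z-boron enolate 11 (not isolated)
Conditions: Bu2BOTf, Et3N, CH2Cl2, −78 to 0 °C; 6, −78 to 0 °C; pH 7 buffer, MeOH, H2O2, 0 °C
Reagents that add atoms: none
Why: Evans syn-aldol through the Z-boron enolate and a Zimmerman–Traxler chair forms C7–C8, the (S)-benzyl auxiliary fixing both new centres (C7, C8) in the syn sense required and overriding the remote C6 centre.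

**Step 8**
Reactants: 12 the aldol adduct
Product: 13 (4S)-4-benzyl-3-[(2S,3R,5E)-3-{[tert-butyl(dimethyl)silyl]oxy}-2-[(4S)-2,2-dimethyl-1,3-dioxolan-4-yl]-8-[(4-methoxyphenyl)methoxy]-5-methyloct-5-enoyl]-1,3-oxazolidin-2-one
Conditions: TBSOTf, 2,6-lutidine, CH2Cl2, −78 to 0 °C
Reagents that add atoms: tert-butyldimethylsilyl trifluoromethanesulfonate CC(C)(C)[Si](C)(C)OS(=O)(=O)C(F)(F)F
Why: Silylation of the hindered C8 hydroxyl, which must stay masked through the organometallic steps and during lactone formation (the descriptor at C7 changes only through CIP priority).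

**Step 9**
Reactants: 13 the silylated imide
Product: 14 (2S,3R,5E)-3-{[tert-butyl(dimethyl)silyl]oxy}-2-[(4S)-2,2-dimethyl-1,3-dioxolan-4-yl]-8-[(4-methoxyphenyl)methoxy]-5-methyloct-5-en-1-ol
Conditions: LiBH4, MeOH (1 equiv), THF/Et2O, 0 °C
Reagents that add atoms: none
Why: Reductive cleavage of the N-acyloxazolidinone at the exocyclic carbonyl gives the C11 primary alcohol without touching C7 and returns the auxiliary.

**Step 10**
Reactants: 14 the primary alcohol
Product: 15 (2S,3R,5E)-3-{[tert-butyl(dimethyl)silyl]oxy}-2-[(4S)-2,2-dimethyl-1,3-dioxolan-4-yl]-8-[(4-methoxyphenyl)methoxy]-5-methyloct-5-enal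
Conditions: Dess–Martin periodinane, pyridine, CH2Cl2, 0 °C to rt
Reagents that add atoms: none
Why: Buffered Dess–Martin oxidation gives the α-branched aldehyde under conditions too mild to epimerise C7 or eliminate the β-oxygens.

**Step 11**
Reactants: 15 the aldehyde
Product: 16 tert-butyl({(3S,4R,6E)-3-[(4S)-2,2-dimethyl-1,3-dioxolan-4-yl]-9-[(4-methoxyphenyl)methoxy]-6-methylnon-6-en-1-yn-4-yl}oxy)dimethylsilane
Conditions: dimethyl (1-diazo-2-oxopropyl)phosphonate, K2CO3, MeOH, 0 °C to rt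
Reagents that add atoms: dimethyl (1-diazo-2-oxopropyl)phosphonate CC(=O)C(=[N+]=[N-])P(=O)(OC)OC
Why: Ohira–Bestmann (Seyferth–Gilbert) homologation turns the C11 aldehyde into the C11≡C13 alkyne with carbonate as the only base.

**Step 12**
Reactants: 16 the terminal alkyne
Product: 18 tert-butyl({(3S,4R,6E)-3-[(4S)-2,2-dimethyl-1,3-dioxolan-4-yl]-2-iodo-9-[(4-methoxyphenyl)methoxy]-6-methylnona-1,6-dien-4-yl}oxy)dimethylsilane, via internal alkenylalane 17 (not isolated)
Conditions: DIBAL-H, Ni(dppp)Cl2 (3 mol %), THF, 0 °C to rt; NIS, 0 °C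
Reagents that add atoms: N-iodosuccinimide O=C1CCC(=O)N1I
Why: Nickel-catalysed α-selective (Markovnikov) hydroalumination puts aluminium on the internal carbon C11, and iodinolysis then gives the 2-iodo-1-alkene.

**Step 13**
Reactants: 18 the iodoalkene acetonide
Product: 19 (2S,3S,4R,6E)-4-{[tert-butyl(dimethyl)silyl]oxy}-3-(1-iodoethenyl)-9-[(4-methoxyphenyl)methoxy]-6-methylnon-6-ene-1,2-diol
Conditions: PPTS (cat.), MeOH, rt
Reagents that add atoms: none
Why: Acid-catalysed transketalisation removes the terminal acetonide, while the hindered secondary TBS ether, the PMB ether and the iodoalkene should be stable.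

**Step 14**
Reactants: 19 the 1,2-diol
Product: 21 tert-butyl({(3S,4R,6E)-2-iodo-9-[(4-methoxyphenyl)methoxy]-6-methyl-3-[(2S)-oxiran-2-yl]nona-1,6-dien-4-yl}oxy)dimethylsilane, via primary tosylate 20 (not isolated)
Conditions: TsCl, Et3N, Bu2SnO (cat.), CH2Cl2, 0 °C to rt; K2CO3, MeOH, rt
Reagents that add atoms: none
Why: Tin-catalysed selective sulfonylation of the primary C5 hydroxyl and 3-exo-tet Williamson closure by the C6 alkoxide form the oxirane without breaking the C6–O bond, so C6 keeps its malic-acid configuration.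

**Step 15**
Reactants: 21 the iodoalkene oxirane
Product: 24 (4S,5R)-4-[(1R,3E)-1-{[tert-butyl(dimethyl)silyl]oxy}-6-[(4-methoxyphenyl)methoxy]-3-methylhex-3-en-1-yl]-5-(hydroxymethyl)-3-methylideneoxolan-2-one, via vinyllithium 22 (not isolated), via lithium carboxylate 23 (not isolated)
Conditions: t-BuLi (2.1 equiv), Et2O, −78 °C; CO2 (dry gas), −78 to −20 °C; (±)-CSA (1.5 equiv), THF, −20 °C to rt
Reagents that add atoms: carbon dioxide O=C=O
Why: Iodine–lithium exchange gives the C11 vinyllithium, which adds to CO2 to form C11–C12; protonation with CSA then lets a carboxylate oxygen open the activated C5–C6 oxirane at C6, forming O–C6 and freeing the C5 hydroxyl. The closest known reaction types are the carboxylation of alkenyllithiums and the acid-promoted lactonisation of 4,5-epoxy acids. The butyrolactone ring closes in the 5-exo-tet mode (the breaking C6–O bond lies outside the new ring), preferred over 6-endo attack at C5. C6 is the only centre that changes: backside attack inverts the (S)-oxirane carbon into the configuration that is 6S in the target, cis to the C8 branch on C7, while C7 and C8 are untouched. The step needs carboxylation to outrun attack of the vinyllithium on the neighbouring oxirane, which the low temperature and the absence of a Lewis acid should secure. It also needs the C8 oxygen to stay out, which the TBS ether secures by blocking acyl–oxygen lactonisation to the 12,8-olide and attack on the oxirane.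

**Step 16**
Reactants: 24 the hydroxymethyl lactone
Product: 25 (2R,3S)-3-[(1R,3E)-1-{[tert-butyl(dimethyl)silyl]oxy}-6-[(4-methoxyphenyl)methoxy]-3-methylhex-3-en-1-yl]-4-methylidene-5-oxooxolane-2-carbaldehyde
Conditions: Dess–Martin periodinane, pyridine, CH2Cl2, 0 °C; used at once
Reagents that add atoms: none
Why: Buffered Dess–Martin oxidation turns the C5 alcohol into the aldehyde without base strong enough to epimerise C6.

**Step 17**
Reactants: 25 the C5 aldehyde
Product: 26 (4S,5R)-4-[(1R,3E)-1-{[tert-butyl(dimethyl)silyl]oxy}-6-[(4-methoxyphenyl)methoxy]-3-methylhex-3-en-1-yl]-5-[(1Z)-2-iodoprop-1-en-1-yl]-3-methylideneoxolan-2-one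
Conditions: EtPPh3I, n-BuLi, THF, rt; I2, −78 °C; NaHMDS, −20 °C; 25, −78 to −20 °C
Reagents that add atoms: ethyltriphenylphosphonium iodide CC[P+](c1ccccc1)(c1ccccc1)c1ccccc1.[I-]; iodine II
Why: Stork–Zhao-type Wittig olefination with the α-iodoethylidene ylide is kinetically Z-selective, placing iodine cis to C6 and so setting the later Z C4=C5 ring alkene.

**Step 18**
Reactants: 26 the Z-vinyl iodide
Product: 27 (4R,5R)-4-[(1R,3E)-1-hydroxy-6-[(4-methoxyphenyl)methoxy]-3-methylhex-3-en-1-yl]-5-[(1Z)-2-iodoprop-1-en-1-yl]-3-methylideneoxolan-2-one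
Conditions: HF·pyridine, pyridine, THF, 0 °C to rt
Reagents that add atoms: none
Why: Buffered HF desilylation frees the C8 hydroxyl before the acid-sensitive oxirane is introduced and without the basic fluoride that could induce lactone migration.

**Step 19**
Reactants: 27 the C8 alcohol
Product: 28 (1R,3E)-1-[(2R,3R)-2-[(1Z)-2-iodoprop-1-en-1-yl]-4-methylidene-5-oxooxolan-3-yl]-6-[(4-methoxyphenyl)methoxy]-3-methylhex-3-en-1-yl furan-3-carboxylate
Conditions: furan-3-carbonyl chloride, pyridine, DMAP (cat.), CH2Cl2, 0 °C to rt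
Reagents that add atoms: furan-3-carbonyl chloride O=C(Cl)c1ccoc1
Why: DMAP-catalysed acylation installs the 3-furoate on the only free hydroxyl and removes the risk of C8–OH attacking the lactone carbonyl.

**Step 20**
Reactants: 28 the furoate
Product: 29 (1R)-1-[(2R,3R)-2-[(1Z)-2-iodoprop-1-en-1-yl]-4-methylidene-5-oxooxolan-3-yl]-2-[(2R,3R)-3-{2-[(4-methoxyphenyl)methoxy]ethyl}-2-methyloxiran-2-yl]ethyl furan-3-carboxylate
Conditions: D-fructose-derived Shi ketone (0.3 equiv), Oxone, K2CO3, Bu4NHSO4, MeCN–DMM / aq. Na2B4O7–EDTA, 0 °C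
Reagents that add atoms: potassium peroxymonosulfate [K+].[O-]S(=O)(=O)OO
Why: Shi asymmetric epoxidation, in which the chiral dioxirane attacks the only electron-rich trans-trisubstituted alkene (C1=C10) through the spiro transition state, should give the 1R,10R oxirane under reagent control and leave the iodoalkene, the methylene lactone and the electron-poor furoate alone.

**Step 21**
Reactants: 29 the epoxide
Product: 30 (1R)-2-[(2R,3R)-3-(2-hydroxyethyl)-2-methyloxiran-2-yl]-1-[(2R,3R)-2-[(1Z)-2-iodoprop-1-en-1-yl]-4-methylidene-5-oxooxolan-3-yl]ethyl furan-3-carboxylate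
Conditions: DDQ, CH2Cl2 / pH 7 phosphate buffer, 0 °C to rt
Reagents that add atoms: none
Why: Oxidative PMB cleavage under buffered neutral conditions frees the C3 primary alcohol without opening the oxirane.

**Step 22**
Reactants: 30 the primary alcohol
Product: 31 (1R)-1-[(2R,3R)-2-[(1Z)-2-iodoprop-1-en-1-yl]-4-methylidene-5-oxooxolan-3-yl]-2-[(2R,3R)-2-methyl-3-(2-oxoethyl)oxiran-2-yl]ethyl furan-3-carboxylate
Conditions: Dess–Martin periodinane, pyridine, CH2Cl2, 0 °C; used crude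
Reagents that add atoms: none
Why: Dess–Martin oxidation gives the β,γ-epoxy aldehyde, which is taken on at once to limit β-elimination.

**Step 23**
Reactants: 31 the iodo aldehyde
Product: 32 (1R,3S,4Z,6S,7R,8R,10R)-1,10-epoxy-8-(furan-3-carbonyloxy)-3-hydroxygermacra-4,11(13)-dien-12,6-olide (CNP0390850.1)
Conditions: CrCl2 (8 equiv), NiCl2 (0.1 equiv), DMSO/THF, rt, slow addition to 2 mM
Reagents that add atoms: none
Why: Intramolecular Nozaki–Hiyama–Kishi coupling forms C3–C4 and the ten-membered ring with retention of the Z alkenyl geometry and tolerance of lactone, ester and oxirane; the C3 carbinol is set by the macrocyclic transition state, which should favour addition to the outward-turned aldehyde face to give 3S, a point that has to be confirmed.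

**Compound list**

1 | tert-butyl(but-3-yn-1-yloxy)dimethylsilane | C#CCCO[Si](C)(C)C(C)(C)C | starting material
2 | [(1E)-4-{[tert-butyl(dimethyl)silyl]oxy}-2-methylbut-1-en-1-yl]dimethylalumane | C[Al](C)/C=C(\C)CCO[Si](C)(C)C(C)(C)C | intermediate
3 | (3E)-6-{[tert-butyl(dimethyl)silyl]oxy}-4-methylhex-3-en-1-ol | OCC/C=C(\C)CCO[Si](C)(C)C(C)(C)C | intermediate
4 | tert-butyl({(3E)-6-[(4-methoxyphenyl)methoxy]-3-methylhex-3-en-1-yl}oxy)dimethylsilane | COc1ccc(COCC/C=C(\C)CCO[Si](C)(C)C(C)(C)C)cc1 | intermediate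
5 | (3E)-6-[(4-methoxyphenyl)methoxy]-3-methylhex-3-en-1-ol | COc1ccc(COCC/C=C(\C)CCO)cc1 | intermediate
6 | (3E)-6-[(4-methoxyphenyl)methoxy]-3-methylhex-3-enal | COc1ccc(COCC/C=C(\C)CC=O)cc1 | intermediate
7 | methyl [(4S)-2,2-dimethyl-1,3-dioxolan-4-yl]acetate | COC(=O)C[C@H]1COC(C)(C)O1 | starting material
8 | [(4S)-2,2-dimethyl-1,3-dioxolan-4-yl]acetic acid | OC(=O)C[C@H]1COC(C)(C)O1 | intermediate
9 | (4S)-4-benzyl-1,3-oxazolidin-2-one | O=C1N[C@@H](Cc2ccccc2)CO1 | starting material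
10 | (4S)-4-benzyl-3-{[(4S)-2,2-dimethyl-1,3-dioxolan-4-yl]acetyl}-1,3-oxazolidin-2-one | O=C1OC[C@H](Cc2ccccc2)N1C(=O)C[C@H]1COC(C)(C)O1 | intermediate
11 | Z-dibutylboron enolate of 10 | CCCCB(CCCC)O/C(=C\[C@H]1COC(C)(C)O1)N1[C@@H](Cc2ccccc2)COC1=O | intermediate
12 | (4S)-4-benzyl-3-[(2R,3R,5E)-2-[(4S)-2,2-dimethyl-1,3-dioxolan-4-yl]-3-hydroxy-8-[(4-methoxyphenyl)methoxy]-5-methyloct-5-enoyl]-1,3-oxazolidin-2-one | O=C1OC[C@H](Cc2ccccc2)N1C(=O)[C@@H]([C@H]1COC(C)(C)O1)[C@H](O)C/C(C)=C/CCOCc1ccc(OC)cc1 | intermediate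
13 | (4S)-4-benzyl-3-[(2S,3R,5E)-3-{[tert-butyl(dimethyl)silyl]oxy}-2-[(4S)-2,2-dimethyl-1,3-dioxolan-4-yl]-8-[(4-methoxyphenyl)methoxy]-5-methyloct-5-enoyl]-1,3-oxazolidin-2-one | O=C1OC[C@H](Cc2ccccc2)N1C(=O)[C@@H]([C@H]1COC(C)(C)O1)[C@H](O[Si](C)(C)C(C)(C)C)C/C(C)=C/CCOCc1ccc(OC)cc1 | intermediate
14 | (2S,3R,5E)-3-{[tert-butyl(dimethyl)silyl]oxy}-2-[(4S)-2,2-dimethyl-1,3-dioxolan-4-yl]-8-[(4-methoxyphenyl)methoxy]-5-methyloct-5-en-1-ol | OC[C@@H]([C@H]1COC(C)(C)O1)[C@H](O[Si](C)(C)C(C)(C)C)C/C(C)=C/CCOCc1ccc(OC)cc1 | intermediate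
15 | (2S,3R,5E)-3-{[tert-butyl(dimethyl)silyl]oxy}-2-[(4S)-2,2-dimethyl-1,3-dioxolan-4-yl]-8-[(4-methoxyphenyl)methoxy]-5-methyloct-5-enal | O=C[C@@H]([C@H]1COC(C)(C)O1)[C@H](O[Si](C)(C)C(C)(C)C)C/C(C)=C/CCOCc1ccc(OC)cc1 | intermediate
16 | tert-butyl({(3S,4R,6E)-3-[(4S)-2,2-dimethyl-1,3-dioxolan-4-yl]-9-[(4-methoxyphenyl)methoxy]-6-methylnon-6-en-1-yn-4-yl}oxy)dimethylsilane | C#C[C@@H]([C@H]1COC(C)(C)O1)[C@H](O[Si](C)(C)C(C)(C)C)C/C(C)=C/CCOCc1ccc(OC)cc1 | intermediate
17 | 2-(diisobutylalumanyl)-1-alkene from 16 (Al on C11) | C=C([Al](CC(C)C)CC(C)C)[C@@H]([C@H]1COC(C)(C)O1)[C@H](O[Si](C)(C)C(C)(C)C)C/C(C)=C/CCOCc1ccc(OC)cc1 | intermediate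
18 | tert-butyl({(3S,4R,6E)-3-[(4S)-2,2-dimethyl-1,3-dioxolan-4-yl]-2-iodo-9-[(4-methoxyphenyl)methoxy]-6-methylnona-1,6-dien-4-yl}oxy)dimethylsilane | C=C(I)[C@@H]([C@H]1COC(C)(C)O1)[C@H](O[Si](C)(C)C(C)(C)C)C/C(C)=C/CCOCc1ccc(OC)cc1 | intermediate
19 | (2S,3S,4R,6E)-4-{[tert-butyl(dimethyl)silyl]oxy}-3-(1-iodoethenyl)-9-[(4-methoxyphenyl)methoxy]-6-methylnon-6-ene-1,2-diol | C=C(I)[C@@H]([C@H](O)CO)[C@H](O[Si](C)(C)C(C)(C)C)C/C(C)=C/CCOCc1ccc(OC)cc1 | intermediate
20 | primary (C1) 4-methylbenzenesulfonate of diol 19 | C=C(I)[C@@H]([C@H](O)COS(=O)(=O)c1ccc(C)cc1)[C@H](O[Si](C)(C)C(C)(C)C)C/C(C)=C/CCOCc1ccc(OC)cc1 | intermediate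
21 | tert-butyl({(3S,4R,6E)-2-iodo-9-[(4-methoxyphenyl)methoxy]-6-methyl-3-[(2S)-oxiran-2-yl]nona-1,6-dien-4-yl}oxy)dimethylsilane | C=C(I)[C@@H]([C@H]1CO1)[C@H](O[Si](C)(C)C(C)(C)C)C/C(C)=C/CCOCc1ccc(OC)cc1 | intermediate
22 | C11 vinyllithium from 21 (Li in place of I) | [Li]C(=C)[C@@H]([C@H]1CO1)[C@H](O[Si](C)(C)C(C)(C)C)C/C(C)=C/CCOCc1ccc(OC)cc1 | intermediate
23 | lithium (3S,4R,6E)-4-{[tert-butyl(dimethyl)silyl]oxy}-9-[(4-methoxyphenyl)methoxy]-6-methyl-2-methylidene-3-[(2S)-oxiran-2-yl]non-6-enoate | [Li+].[O-]C(=O)C(=C)[C@@H]([C@H]1CO1)[C@H](O[Si](C)(C)C(C)(C)C)C/C(C)=C/CCOCc1ccc(OC)cc1 | intermediate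
24 | (4S,5R)-4-[(1R,3E)-1-{[tert-butyl(dimethyl)silyl]oxy}-6-[(4-methoxyphenyl)methoxy]-3-methylhex-3-en-1-yl]-5-(hydroxymethyl)-3-methylideneoxolan-2-one | C=C1C(=O)O[C@@H](CO)[C@H]1[C@H](O[Si](C)(C)C(C)(C)C)C/C(C)=C/CCOCc1ccc(OC)cc1 | intermediate
25 | (2R,3S)-3-[(1R,3E)-1-{[tert-butyl(dimethyl)silyl]oxy}-6-[(4-methoxyphenyl)methoxy]-3-methylhex-3-en-1-yl]-4-methylidene-5-oxooxolane-2-carbaldehyde | C=C1C(=O)O[C@@H](C=O)[C@H]1[C@H](O[Si](C)(C)C(C)(C)C)C/C(C)=C/CCOCc1ccc(OC)cc1 | intermediate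
26 | (4S,5R)-4-[(1R,3E)-1-{[tert-butyl(dimethyl)silyl]oxy}-6-[(4-methoxyphenyl)methoxy]-3-methylhex-3-en-1-yl]-5-[(1Z)-2-iodoprop-1-en-1-yl]-3-methylideneoxolan-2-one | C=C1C(=O)O[C@@H](/C=C(/C)I)[C@H]1[C@H](O[Si](C)(C)C(C)(C)C)C/C(C)=C/CCOCc1ccc(OC)cc1 | intermediate
27 | (4R,5R)-4-[(1R,3E)-1-hydroxy-6-[(4-methoxyphenyl)methoxy]-3-methylhex-3-en-1-yl]-5-[(1Z)-2-iodoprop-1-en-1-yl]-3-methylideneoxolan-2-one | C=C1C(=O)O[C@@H](/C=C(/C)I)[C@H]1[C@H](O)C/C(C)=C/CCOCc1ccc(OC)cc1 | intermediate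
28 | (1R,3E)-1-[(2R,3R)-2-[(1Z)-2-iodoprop-1-en-1-yl]-4-methylidene-5-oxooxolan-3-yl]-6-[(4-methoxyphenyl)methoxy]-3-methylhex-3-en-1-yl furan-3-carboxylate | C=C1C(=O)O[C@@H](/C=C(/C)I)[C@H]1[C@H](OC(=O)c1ccoc1)C/C(C)=C/CCOCc1ccc(OC)cc1 | intermediate
29 | (1R)-1-[(2R,3R)-2-[(1Z)-2-iodoprop-1-en-1-yl]-4-methylidene-5-oxooxolan-3-yl]-2-[(2R,3R)-3-{2-[(4-methoxyphenyl)methoxy]ethyl}-2-methyloxiran-2-yl]ethyl furan-3-carboxylate | C=C1C(=O)O[C@@H](/C=C(/C)I)[C@H]1[C@H](OC(=O)c1ccoc1)C[C@@]1(C)O[C@@H]1CCOCc1ccc(OC)cc1 | intermediate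
30 | (1R)-2-[(2R,3R)-3-(2-hydroxyethyl)-2-methyloxiran-2-yl]-1-[(2R,3R)-2-[(1Z)-2-iodoprop-1-en-1-yl]-4-methylidene-5-oxooxolan-3-yl]ethyl furan-3-carboxylate | C=C1C(=O)O[C@@H](/C=C(/C)I)[C@H]1[C@H](OC(=O)c1ccoc1)C[C@@]1(C)O[C@@H]1CCO | intermediate
31 | (1R)-1-[(2R,3R)-2-[(1Z)-2-iodoprop-1-en-1-yl]-4-methylidene-5-oxooxolan-3-yl]-2-[(2R,3R)-2-methyl-3-(2-oxoethyl)oxiran-2-yl]ethyl furan-3-carboxylate | C=C1C(=O)O[C@@H](/C=C(/C)I)[C@H]1[C@H](OC(=O)c1ccoc1)C[C@@]1(C)O[C@@H]1CC=O | intermediate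
32 | (1R,3S,4Z,6S,7R,8R,10R)-1,10-epoxy-8-(furan-3-carbonyloxy)-3-hydroxygermacra-4,11(13)-dien-12,6-olide (CNP0390850.1) | C=C1C(=O)O[C@H]2/C=C(/C)[C@@H](O)C[C@H]3O[C@]3(C)C[C@@H](OC(=O)c3ccoc3)[C@@H]12 | target

**Count and risks**

Total: 23 steps. Longest linear sequence: 21 steps (steps 1–4, then 7–23); steps 5–6 form the second branch.

Step 23 (ring closure). The risk is poor facial selectivity at C3 in the ring-closing addition, made worse if slow closure gives the β,γ-epoxy aldehyde time to eliminate. The fallback sets out from 31 and moves the control of C3 from the C–C bond formation to a ketone reduction. The cyclisation mixture, containing the (3R)-alcohol 3-epi-32 F1 beside 32, is oxidised as a whole (Dess–Martin periodinane, pyridine) to the ten-membered (4Z)-en-3-one F2. This enone is reduced with catecholborane and the (R)-CBS oxazaborolidine at −78 °C, where reagent control should deliver the 3S carbinol; the sequence returns to the route at 32.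

Step 17 (Z-iodo-olefination). The risk is base-induced epimerisation at C6 of the α-acyloxy aldehyde, conjugate addition of the ylide to the methylene lactone, and erosion of Z-selectivity. The fallback sets out from 25 and builds the trisubstituted haloalkene by cross-coupling instead of a Wittig reaction. Ramirez olefination (CBr4, PPh3, Zn, CH2Cl2) gives the 5-(2,2-dibromoethenyl) lactone F3. Trans-selective palladium-catalysed Negishi methylation (MeZnCl, Pd(DPEphos)Cl2), which replaces the bromine trans to C6, gives the 5-[(1Z)-2-bromoprop-1-en-1-yl] lactone F4. Stannylation (Me3SnSnMe3, Pd(PPh3)4) gives the 5-[(1Z)-2-(trimethylstannyl)prop-1-en-1-yl] lactone F5, and iododestannylation (I2, CH2Cl2, 0 °C) with retention returns to the route at 26.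

Step 15 (CO2 lactone formation). The risk is ring closure of the vinyllithium onto the neighbouring oxirane before carboxylation, and loss of the silyl ether on acidification. The fallback sets out from 21 and replaces the organolithium by palladium-catalysed carbonylation. Methoxycarbonylation (Pd(OAc)2, dppf, CO 1 atm, MeOH, Et3N, DMF, 50 °C) gives the methyl 2-methylidene ester F6 with the oxirane untouched. Me3SnOH (1,2-dichloroethane, 60 °C) cleaves the ester to the 2-methylidene epoxy acid F7, which closes 5-exo with catalytic CSA and returns to the route at 24.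

**Further compounds**

F1 | step 23 | 3-epi-32, the (3R)-alcohol | C=C1C(=O)O[C@H]2/C=C(/C)[C@H](O)C[C@H]3O[C@]3(C)C[C@@H](OC(=O)c3ccoc3)[C@@H]12
F2 | step 23 | ten-membered (4Z)-en-3-one (3-dehydro-32) | C=C1C(=O)O[C@H]2/C=C(/C)C(=O)C[C@H]3O[C@]3(C)C[C@@H](OC(=O)c3ccoc3)[C@@H]12
F3 | step 17 | (4S,5R)-4-[(1R,3E)-1-{[tert-butyl(dimethyl)silyl]oxy}-6-[(4-methoxyphenyl)methoxy]-3-methylhex-3-en-1-yl]-5-(2,2-dibromoethenyl)-3-methylideneoxolan-2-one | C=C1C(=O)O[C@@H](C=C(Br)Br)[C@H]1[C@H](O[Si](C)(C)C(C)(C)C)C/C(C)=C/CCOCc1ccc(OC)cc1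
F4 | step 17 | 5-[(1Z)-2-bromoprop-1-en-1-yl] analogue of 26 | C=C1C(=O)O[C@@H](/C=C(/C)Br)[C@H]1[C@H](O[Si](C)(C)C(C)(C)C)C/C(C)=C/CCOCc1ccc(OC)cc1
F5 | step 17 | 5-[(1Z)-2-(trimethylstannyl)prop-1-en-1-yl] analogue of 26 | C=C1C(=O)O[C@@H](/C=C(/C)[Sn](C)(C)C)[C@H]1[C@H](O[Si](C)(C)C(C)(C)C)C/C(C)=C/CCOCc1ccc(OC)cc1
F6 | step 15 | methyl (3S,4R,6E)-4-{[tert-butyl(dimethyl)silyl]oxy}-9-[(4-methoxyphenyl)methoxy]-6-methyl-2-methylidene-3-[(2S)-oxiran-2-yl]non-6-enoate | COC(=O)C(=C)[C@@H]([C@H]1CO1)[C@H](O[Si](C)(C)C(C)(C)C)C/C(C)=C/CCOCc1ccc(OC)cc1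
F7 | step 15 | (3S,4R,6E)-4-{[tert-butyl(dimethyl)silyl]oxy}-9-[(4-methoxyphenyl)methoxy]-6-methyl-2-methylidene-3-[(2S)-oxiran-2-yl]non-6-enoic acid | OC(=O)C(=C)[C@@H]([C@H]1CO1)[C@H](O[Si](C)(C)C(C)(C)C)C/C(C)=C/CCOCc1ccc(OC)cc1
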